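## Retrosynthetic overview

1. 19 ⇒ 14 + 15: the last operation makes both core rings. Enolate addition–elimination on a ketene dithioacetal and Dieckmann closure give the carbocycle; the acid quench then closes the dihydropyranone.
2. 14 ⇒ 12 (CS2/MeI at the only enolisable ketone position, then side-chain ester hydrolysis); 12 ⇒ 11 by catalytic asymmetric prenylation (quaternary centre) ⇒ 10 + 6.
3. 10 ⇒ 8 ⇒ 7: catalytic desymmetrisation of 3-propylglutaric anhydride sets the propyl-bearing centre.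
4. 6 ⇒ 5 ⇒ 4 ⇒ 3 ⇒ 1: Rh-catalysed asymmetric conjugate isopropenylation of a cyclobutenoate sets both cyclobutane centres.
5. Ring order: cyclobutane (bought) → six-membered carbocycle → dihydropyranone, the last two in one flask.

Assumption: numbered compounds are the fragment starting materials and everything carried through the route, other atom-donating reagents are given with SMILES on the "Reagents that add atoms" line, and in steps 2, 5 and 8 the catalyst antipode that delivers the drawn configuration is used (sense not established for these substrates).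

## Route

Step 1
Reactants: 1 methyl 3,3-dimethylcyclobutane-1-carboxylate
Product: 3 methyl 3,3-dimethylcyclobut-1-ene-1-carboxylate, via alpha-phenylselanyl ester 2 (not isolated)
Conditions: LDA, THF, −78 °C; PhSeBr; then 30% H2O2, pyridine, CH2Cl2, 0 → 23 °C
Reagents that add atoms: none
Why: α-Selenenylation of the ester enolate followed by selenoxide syn-elimination (Reich/Sharpless dehydrogenation) gives the strained but isolable cyclobutene ester, and no stereocentre is formed.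

Step 2
Reactants: 3 methyl 3,3-dimethylcyclobut-1-ene-1-carboxylate
Product: 4 methyl (1R,2R)-3,3-dimethyl-2-(prop-1-en-2-yl)cyclobutane-1-carboxylate
Conditions: isopropenyl-B(pin) (2.5 equiv), [Rh(cod)OH]2 (3 mol%), the enantiomer of BINAP (7 mol%) that gives the 1R,2R ester, KOH (0.3 equiv), dioxane/H2O 10:1, 50 °C
Reagents that add atoms: isopropenylboronic acid pinacol ester, CC(=C)B1OC(C)(C)C(C)(C)O1
Why: Hayashi–Miyaura Rh-catalysed asymmetric 1,4-addition, in which ligand-controlled syn-carborhodation of the strained enoate sets C2 (R), and protonation of the rhodium enolate, backed by base equilibration of the ester α-carbon, sets the trans C1 (R).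

Step 3
Reactants: 4 methyl (1R,2R)-3,3-dimethyl-2-(prop-1-en-2-yl)cyclobutane-1-carboxylate
Product: 5 [(1R,2R)-3,3-dimethyl-2-(prop-1-en-2-yl)cyclobutyl]methanol
Conditions: LiAlH4, Et2O, 0 °C
Reagents that add atoms: none
Why: Hydride reduction of the ester to the primary alcohol leaves the isolated alkene and both stereocentres untouched.

Step 4
Reactants: 5 [(1R,2R)-3,3-dimethyl-2-(prop-1-en-2-yl)cyclobutyl]methanol
Product: 6 (1R,2R)-1-(iodomethyl)-3,3-dimethyl-2-(prop-1-en-2-yl)cyclobutane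
Conditions: I2, PPh3, imidazole, CH2Cl2, 0 → 23 °C
Reagents that add atoms: iodine, II
Why: Appel iodination proceeds by SN2 at the exocyclic CH2, so no cyclobutylcarbinyl cation (and no ring expansion) is involved and the ring stereocentres are retained.

Step 5
Reactants: 7 3-propylglutaric anhydride
Product: 8 (3S)-3-(2-methoxy-2-oxoethyl)hexanoic acid
Conditions: MeOH (10 equiv), (DHQD)2AQN (10 mol%), Et2O, −40 °C
Reagents that add atoms: methanol, CO
Why: Cinchona-alkaloid-catalysed enantioselective methanolysis of the prochiral anhydride (Deng desymmetrisation) delivers methanol to one enantiotopic carbonyl and sets the propyl-bearing centre, (S) here and (R) in the target after the priority change.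

Step 6
Reactants: 8 (3S)-3-(2-methoxy-2-oxoethyl)hexanoic acid
Product: 10 1-tert-butyl 7-methyl (5S)-3-oxo-5-propylheptanedioate, via acyl imidazolide 9 (not isolated)
Conditions: CDI, THF, 23 °C; then KO2CCH2CO2tBu, MgCl2, Et3N, MeCN/THF, 23 → 40 °C; aq. HCl work-up
Reagents that add atoms: potassium 3-tert-butoxy-3-oxopropanoate, CC(C)(C)OC(=O)CC(=O)[O-].[K+]
Why: Masamune–Brooks chain extension, in which the acyl imidazolide C-acylates the magnesium malonate half-ester and the adduct decarboxylates to the β-keto ester, with the methyl ester and the stereocentre as spectators.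

Step 7
Reactants: 10 1-tert-butyl 7-methyl (5S)-3-oxo-5-propylheptanedioate; 6 (1R,2R)-1-(iodomethyl)-3,3-dimethyl-2-(prop-1-en-2-yl)cyclobutane
Product: 11 1-tert-butyl 7-methyl (2RS,5S)-2-{[(1R,2R)-3,3-dimethyl-2-(prop-1-en-2-yl)cyclobutyl]methyl}-3-oxo-5-propylheptanedioate
Conditions: NaH (1.05 equiv), THF/DMF, 0 → 40 °C
Reagents that add atoms: none
Why: C-Alkylation of the β-keto ester sodium enolate by SN2 on the primary iodide; the new C2 centre forms as a mixture and is re-set in step 8.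

Step 8
Reactants: 11 1-tert-butyl 7-methyl (2RS,5S)-2-{[(1R,2R)-3,3-dimethyl-2-(prop-1-en-2-yl)cyclobutyl]methyl}-3-oxo-5-propylheptanedioate
Product: 12 1-tert-butyl 7-methyl (2S,5S)-2-{[(1S,2R)-3,3-dimethyl-2-(prop-1-en-2-yl)cyclobutyl]methyl}-2-(3-methylbut-2-en-1-yl)-3-oxo-5-propylheptanedioate
Conditions: prenyl bromide (1.5 equiv), (S,S)-3,4,5-trifluorophenyl-NAS bromide (3 mol%), CsOH·H2O, toluene, −40 °C
Reagents that add atoms: prenyl bromide, CC(C)=CCBr
Why: Asymmetric phase-transfer alkylation of an α-substituted tert-butyl β-keto ester (Maruoka type), in which the chiral ammonium enolate ion pair exposes one face to prenyl bromide and sets the quaternary centre (2S here, 6R in the target).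

Step 9
Reactants: 12 1-tert-butyl 7-methyl (2S,5S)-2-{[(1S,2R)-3,3-dimethyl-2-(prop-1-en-2-yl)cyclobutyl]methyl}-2-(3-methylbut-2-en-1-yl)-3-oxo-5-propylheptanedioate
Product: 13 1-tert-butyl 7-methyl (2S,5R)-4-[bis(methylsulfanyl)methylidene]-2-{[(1S,2R)-3,3-dimethyl-2-(prop-1-en-2-yl)cyclobutyl]methyl}-2-(3-methylbut-2-en-1-yl)-3-oxo-5-propylheptanedioate
Conditions: NaH (2.2 equiv), CS2, DMF, 0 °C; then MeI (2.5 equiv), 0 → 23 °C
Reagents that add atoms: carbon disulfide, S=C=S; iodomethane, CI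
Why: α-Oxo ketene dithioacetal formation (enolate dithiocarboxylation, double S-methylation) occurs at C4, the only enolisable ketone α-carbon because C2 is quaternary; no stereocentre changes (C5 becomes R by priority only).

Step 10
Reactants: 13 1-tert-butyl 7-methyl (2S,5R)-4-[bis(methylsulfanyl)methylidene]-2-{[(1S,2R)-3,3-dimethyl-2-(prop-1-en-2-yl)cyclobutyl]methyl}-2-(3-methylbut-2-en-1-yl)-3-oxo-5-propylheptanedioate
Product: 14 (3R,6S)-4-[bis(methylsulfanyl)methylidene]-6-(tert-butoxycarbonyl)-6-{[(1S,2R)-3,3-dimethyl-2-(prop-1-en-2-yl)cyclobutyl]methyl}-9-methyl-5-oxo-3-propyldec-8-enoic acid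
Conditions: LiOH·H2O (1.5 equiv), THF/H2O 3:1, 0 °C; then 1 M HCl to pH 3
Reagents that add atoms: lithium hydroxide, [Li+].[OH-]
Why: Saponification is selective for the unhindered primary methyl ester over the tert-butyl ester on the quaternary carbon, and the push–pull ketone is deactivated towards retro-Claisen cleavage.

Step 11
Reactants: 14 (3R,6S)-4-[bis(methylsulfanyl)methylidene]-6-(tert-butoxycarbonyl)-6-{[(1S,2R)-3,3-dimethyl-2-(prop-1-en-2-yl)cyclobutyl]methyl}-9-methyl-5-oxo-3-propyldec-8-enoic acid; 15 4-methyl-4-[(trimethylsilyl)oxy]pentan-2-one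
Product: 19 (3R)-3-[(6R)-6-{[(1S,2R)-3,3-dimethyl-2-(prop-1-en-2-yl)cyclobutyl]methyl}-5-hydroxy-2,2-dimethyl-6-(3-methylbut-2-en-1-yl)-4,7-dioxo-3,4,6,7-tetrahydro-2H-chromen-8-yl]hexanoic acid, via substitution adduct 16 (not isolated), via Dieckmann product 17 (not isolated), via desilylated alcohol 18 (not isolated)
Conditions: 15 (2.2 equiv), KHMDS (3.3 equiv), THF, −78 → 50 °C; then 2 M HCl, THF, 23 °C
Reagents that add atoms: none
Why: Proposed new method: the kinetic potassium enolate of 15 adds to the bis(methylsulfanyl) carbon of the non-enolisable ketene dithioacetal and expels MeS− (16), the doubly activated CH2 so created is deprotonated and closes onto the tert-butyl ester in a 6-exo Claisen (Dieckmann) step (17), and on acidification the unmasked tertiary alcohol (18) displaces the remaining MeS group at the now doubly activated vinylogous thioester carbon, so the pyran oxygen ends up only on the sulfur-bearing carbon (dehydrative attack at the enol carbon is reversible in aqueous acid), the carboxylate side chain is inert as an electrophile and no stereocentre is touched; closest known reactions are the Junjappa–Ila [3+3] annulation of α-oxo ketene dithioacetals with ketone enolates, the Claisen cyclisation of triketo esters to acylphloroglucinols and the O-cyclisation of hydroxy ketene dithioacetals to 2-(methylsulfanyl)chromones.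

## Compound list

1 | methyl 3,3-dimethylcyclobutane-1-carboxylate | COC(=O)C1CC(C)(C)C1 | starting material
2 | methyl 3,3-dimethyl-1-(phenylselanyl)cyclobutane-1-carboxylate | COC(=O)C1([Se]c2ccccc2)CC(C)(C)C1 | intermediate
3 | methyl 3,3-dimethylcyclobut-1-ene-1-carboxylate | COC(=O)C1=CC(C)(C)C1 | intermediate
4 | methyl (1R,2R)-3,3-dimethyl-2-(prop-1-en-2-yl)cyclobutane-1-carboxylate (trans) | C=C(C)[C@H]1[C@H](C(=O)OC)CC1(C)C | intermediate
5 | [(1R,2R)-3,3-dimethyl-2-(prop-1-en-2-yl)cyclobutyl]methanol | C=C(C)[C@H]1[C@H](CO)CC1(C)C | intermediate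
6 | (1R,2R)-1-(iodomethyl)-3,3-dimethyl-2-(prop-1-en-2-yl)cyclobutane | C=C(C)[C@H]1[C@H](CI)CC1(C)C | intermediate
7 | 3-propylglutaric anhydride (4-propyloxane-2,6-dione) | CCCC1CC(=O)OC(=O)C1 | starting material
8 | (3S)-3-(2-methoxy-2-oxoethyl)hexanoic acid | OC(=O)C[C@H](CCC)CC(=O)OC | intermediate
9 | methyl (3S)-3-[2-(1H-imidazol-1-yl)-2-oxoethyl]hexanoate | O=C(C[C@H](CCC)CC(=O)OC)n1ccnc1 | intermediate
10 | 1-tert-butyl 7-methyl (5S)-3-oxo-5-propylheptanedioate | CC(C)(C)OC(=O)CC(=O)C[C@H](CCC)CC(=O)OC | intermediate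
11 | 1-tert-butyl 7-methyl (2RS,5S)-2-{[(1R,2R)-3,3-dimethyl-2-(prop-1-en-2-yl)cyclobutyl]methyl}-3-oxo-5-propylheptanedioate (C2 epimers) | C=C(C)[C@H]1[C@H](CC(C(=O)OC(C)(C)C)C(=O)C[C@H](CCC)CC(=O)OC)CC1(C)C | intermediate
12 | 1-tert-butyl 7-methyl (2S,5S)-2-{[(1S,2R)-3,3-dimethyl-2-(prop-1-en-2-yl)cyclobutyl]methyl}-2-(3-methylbut-2-en-1-yl)-3-oxo-5-propylheptanedioate | C=C(C)[C@H]1[C@H](C[C@@](CC=C(C)C)(C(=O)OC(C)(C)C)C(=O)C[C@H](CCC)CC(=O)OC)CC1(C)C | intermediate
13 | 1-tert-butyl 7-methyl (2S,5R)-4-[bis(methylsulfanyl)methylidene]-2-{[(1S,2R)-3,3-dimethyl-2-(prop-1-en-2-yl)cyclobutyl]methyl}-2-(3-methylbut-2-en-1-yl)-3-oxo-5-propylheptanedioate | C=C(C)[C@H]1[C@H](C[C@@](CC=C(C)C)(C(=O)OC(C)(C)C)C(=O)C(=C(SC)SC)[C@H](CCC)CC(=O)OC)CC1(C)C | intermediate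
14 | (3R,6S)-4-[bis(methylsulfanyl)methylidene]-6-(tert-butoxycarbonyl)-6-{[(1S,2R)-3,3-dimethyl-2-(prop-1-en-2-yl)cyclobutyl]methyl}-9-methyl-5-oxo-3-propyldec-8-enoic acid | C=C(C)[C@H]1[C@H](C[C@@](CC=C(C)C)(C(=O)OC(C)(C)C)C(=O)C(=C(SC)SC)[C@H](CCC)CC(=O)O)CC1(C)C | intermediate
15 | 4-methyl-4-[(trimethylsilyl)oxy]pentan-2-one | CC(=O)CC(C)(C)O[Si](C)(C)C | starting material
16 | (3R,6S)-6-(tert-butoxycarbonyl)-6-{[(1S,2R)-3,3-dimethyl-2-(prop-1-en-2-yl)cyclobutyl]methyl}-9-methyl-4-{5-methyl-1-(methylsulfanyl)-3-oxo-5-[(trimethylsilyl)oxy]hexylidene}-5-oxo-3-propyldec-8-enoic acid (E/Z mixture) | C=C(C)[C@H]1[C@H](C[C@@](CC=C(C)C)(C(=O)OC(C)(C)C)C(=O)C(=C(SC)CC(=O)CC(C)(C)O[Si](C)(C)C)[C@H](CCC)CC(=O)O)CC1(C)C | intermediate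
17 | (3R)-3-[(5R)-5-{[(1S,2R)-3,3-dimethyl-2-(prop-1-en-2-yl)cyclobutyl]methyl}-4-hydroxy-5-(3-methylbut-2-en-1-yl)-3-{3-methyl-3-[(trimethylsilyl)oxy]butanoyl}-2-(methylsulfanyl)-6-oxocyclohexa-1,3-dien-1-yl]hexanoic acid | C=C(C)[C@H]1[C@H](C[C@]2(CC=C(C)C)C(=O)C([C@H](CCC)CC(=O)O)=C(SC)C(C(=O)CC(C)(C)O[Si](C)(C)C)=C2O)CC1(C)C | intermediate
18 | (3R)-3-[(5R)-5-{[(1S,2R)-3,3-dimethyl-2-(prop-1-en-2-yl)cyclobutyl]methyl}-4-hydroxy-3-(3-hydroxy-3-methylbutanoyl)-5-(3-methylbut-2-en-1-yl)-2-(methylsulfanyl)-6-oxocyclohexa-1,3-dien-1-yl]hexanoic acid | C=C(C)[C@H]1[C@H](C[C@]2(CC=C(C)C)C(=O)C([C@H](CCC)CC(=O)O)=C(SC)C(C(=O)CC(C)(C)O)=C2O)CC1(C)C | intermediate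
19 | (3R)-3-[(6R)-6-{[(1S,2R)-3,3-dimethyl-2-(prop-1-en-2-yl)cyclobutyl]methyl}-5-hydroxy-2,2-dimethyl-6-(3-methylbut-2-en-1-yl)-4,7-dioxo-3,4,6,7-tetrahydro-2H-chromen-8-yl]hexanoic acid (CNP0358381.1) | C=C(C)[C@H]1[C@H](C[C@]2(CC=C(C)C)C(=O)C([C@H](CCC)CC(=O)O)=C3OC(C)(C)CC(=O)C3=C2O)CC1(C)C | target

## Step count and risks

Total step count: 11. Longest linear sequence: 9 steps (1, 2, 3, 4, 7, 8, 9, 10, 11).

**Step 11 (most likely to fail).** The stabilised carbanion of 16 must attack a tert-butyl ester on a quaternary carbon, and the crowded ketene dithioacetal may react sluggishly. The allylic propyl-bearing hydrogen could also epimerise under excess enolate. The fallback changes the acyl donor at the quaternary carbon from tert-butyl to methyl and rebuilds the substrate accordingly. It sets out from 9: step 6 run with potassium monomethyl malonate gives dimethyl (5S)-3-oxo-5-propylheptanedioate F1. Alkylation with 6 gives the C2-epimeric keto diester F2, and phase-transfer prenylation as in step 8 gives the quaternary dimethyl ester F3. CS2/MeI then gives the ketene dithioacetal F4, and LiOH at 0 °C cleaves only the unhindered side-chain ester to give the acid F5. The enolate of 15 gives the methyl-ester substitution adduct F6, whose methyl ester is a much better Claisen acceptor. The fallback comes back to the route at 17.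

**Step 8.** Phase-transfer alkylation is well precedented for cyclic tert-butyl β-keto esters but thinly for acyclic ones, so the selectivity at the quaternary carbon may be modest. The fallback sets the centre on a malonate instead, where this catalysis is best established, and sets out from 6. tert-Butyl 2,2-diphenylethyl malonate F7 (from mono-tert-butyl malonate, 2,2-diphenylethanol and DCC) is alkylated with 6 (NaH, DMF) to the monoalkyl malonate F8. Park–Jew phase-transfer prenylation (prenyl bromide, (S,S)-3,4,5-trifluorophenyl-NAS bromide, 50% KOH, toluene, −40 °C) gives the quaternary diester F9. 1 M KOH/MeOH removes only the diphenylethyl ester to give the half acid F10, and Ghosez's reagent gives the acid chloride F11. Separately, commercial (R)-4-propyldihydrofuran-2(3H)-one is opened with TMSI then MeOH to methyl (3R)-3-(iodomethyl)hexanoate F12, and zinc dust converts it into the alkylzinc iodide F13. Pd(PPh3)4-catalysed Negishi acylation of F11 with F13 comes back to the route at 12.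

**Step 2.** The β-carbon of 3 is neopentyl-like, and Rh-catalysed alkenyl transfer to such a cyclobutenoate is an untested extension. The fallback uses auxiliary-controlled cuprate addition and sets out from 3. LiOH gives 3,3-dimethylcyclobut-1-ene-1-carboxylic acid F14. PivCl/Et3N followed by lithiated (S)-4-phenyloxazolidin-2-one gives the N-enoyl imide F15. Isopropenylmagnesium bromide with CuBr·SMe2 (THF, −40 °C) adds anti to the phenyl group to give the trans conjugate adduct F16. LiBH4 removes the auxiliary reductively and comes back to the route at 5.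

Further compounds

F1 | step 11 | dimethyl (5S)-3-oxo-5-propylheptanedioate | COC(=O)CC(=O)C[C@H](CCC)CC(=O)OC
F2 | step 11 | dimethyl (2RS,5S)-2-{[(1R,2R)-3,3-dimethyl-2-(prop-1-en-2-yl)cyclobutyl]methyl}-3-oxo-5-propylheptanedioate | C=C(C)[C@H]1[C@H](CC(C(=O)OC)C(=O)C[C@H](CCC)CC(=O)OC)CC1(C)C
F3 | step 11 | dimethyl (2S,5S)-2-{[(1S,2R)-3,3-dimethyl-2-(prop-1-en-2-yl)cyclobutyl]methyl}-2-(3-methylbut-2-en-1-yl)-3-oxo-5-propylheptanedioate | C=C(C)[C@H]1[C@H](C[C@@](CC=C(C)C)(C(=O)OC)C(=O)C[C@H](CCC)CC(=O)OC)CC1(C)C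
F4 | step 11 | dimethyl (2S,5R)-4-[bis(methylsulfanyl)methylidene]-2-{[(1S,2R)-3,3-dimethyl-2-(prop-1-en-2-yl)cyclobutyl]methyl}-2-(3-methylbut-2-en-1-yl)-3-oxo-5-propylheptanedioate | C=C(C)[C@H]1[C@H](C[C@@](CC=C(C)C)(C(=O)OC)C(=O)C(=C(SC)SC)[C@H](CCC)CC(=O)OC)CC1(C)C
F5 | step 11 | (3R,6S)-4-[bis(methylsulfanyl)methylidene]-6-{[(1S,2R)-3,3-dimethyl-2-(prop-1-en-2-yl)cyclobutyl]methyl}-6-(methoxycarbonyl)-9-methyl-5-oxo-3-propyldec-8-enoic acid | C=C(C)[C@H]1[C@H](C[C@@](CC=C(C)C)(C(=O)OC)C(=O)C(=C(SC)SC)[C@H](CCC)CC(=O)O)CC1(C)C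
F6 | step 11 | (3R,6S)-6-{[(1S,2R)-3,3-dimethyl-2-(prop-1-en-2-yl)cyclobutyl]methyl}-6-(methoxycarbonyl)-9-methyl-4-{5-methyl-1-(methylsulfanyl)-3-oxo-5-[(trimethylsilyl)oxy]hexylidene}-5-oxo-3-propyldec-8-enoic acid | C=C(C)[C@H]1[C@H](C[C@@](CC=C(C)C)(C(=O)OC)C(=O)C(=C(SC)CC(=O)CC(C)(C)O[Si](C)(C)C)[C@H](CCC)CC(=O)O)CC1(C)C
F7 | step 8 | tert-butyl 2,2-diphenylethyl propanedioate | CC(C)(C)OC(=O)CC(=O)OCC(c1ccccc1)c1ccccc1
F8 | step 8 | 1-tert-butyl 3-(2,2-diphenylethyl) (2RS)-2-{[(1R,2R)-3,3-dimethyl-2-(prop-1-en-2-yl)cyclobutyl]methyl}propanedioate | C=C(C)[C@H]1[C@H](CC(C(=O)OC(C)(C)C)C(=O)OCC(c2ccccc2)c2ccccc2)CC1(C)C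
F9 | step 8 | 1-tert-butyl 3-(2,2-diphenylethyl) (2S)-2-{[(1S,2R)-3,3-dimethyl-2-(prop-1-en-2-yl)cyclobutyl]methyl}-2-(3-methylbut-2-en-1-yl)propanedioate | C=C(C)[C@H]1[C@H](C[C@@](CC=C(C)C)(C(=O)OC(C)(C)C)C(=O)OCC(c2ccccc2)c2ccccc2)CC1(C)C
F10 | step 8 | (2S)-2-(tert-butoxycarbonyl)-2-{[(1S,2R)-3,3-dimethyl-2-(prop-1-en-2-yl)cyclobutyl]methyl}-5-methylhex-4-enoic acid | C=C(C)[C@H]1[C@H](C[C@@](CC=C(C)C)(C(=O)OC(C)(C)C)C(=O)O)CC1(C)C
F11 | step 8 | tert-butyl (2R)-2-(chlorocarbonyl)-2-{[(1S,2R)-3,3-dimethyl-2-(prop-1-en-2-yl)cyclobutyl]methyl}-5-methylhex-4-enoate | C=C(C)[C@H]1[C@H](C[C@@](CC=C(C)C)(C(=O)OC(C)(C)C)C(=O)Cl)CC1(C)C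
F12 | step 8 | methyl (3R)-3-(iodomethyl)hexanoate | IC[C@H](CCC)CC(=O)OC
F13 | step 8 | [(2R)-2-(2-methoxy-2-oxoethyl)pentyl]zinc iodide | I[Zn]C[C@H](CCC)CC(=O)OC
F14 | step 2 | 3,3-dimethylcyclobut-1-ene-1-carboxylic acid | OC(=O)C1=CC(C)(C)C1
F15 | step 2 | (4S)-3-(3,3-dimethylcyclobut-1-ene-1-carbonyl)-4-phenyl-1,3-oxazolidin-2-one | O=C(C1=CC(C)(C)C1)N1[C@@H](c2ccccc2)COC1=O
F16 | step 2 | (4S)-3-[(1R,2R)-3,3-dimethyl-2-(prop-1-en-2-yl)cyclobutane-1-carbonyl]-4-phenyl-1,3-oxazolidin-2-one | C=C(C)[C@H]1[C@H](C(=O)N2[C@@H](c3ccccc3)COC2=O)CC1(C)C
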